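**Plan**
- Retrosynthetic cuts, in order: (i) the 14 O–benzyl bonds and a blocking C8–Br on the lower unit (one hydrogenolysis); (ii) the upper pyran ring across O1–C2 and C3–C4 (retro-oxa-[4+2]), giving an o-quinone methide and a (Z)-styryl gallate; (iii) the interflavan C4–C6 bond (aryl Grignard + salicylaldehyde); (iv) the enol ester C–O bond (alkyne + acid).
- Forward: both rings of the lower flavan come intact from (−)-epicatechin, which is blocked at C8 (Br), iodinated at C6, galloylated, metalated at C6 and added to the A-ring aldehyde carbon (the future C4). The upper pyran ring is closed last.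
- Enabling feature: the A-ring phenol oxygen (future O1) is ortho to the benzylic carbon C4 that carries the electron-rich D ring, so loss of water gives the heterodiene O=C8a–C4a=C4. The para-oxygenated B ring polarises the enol ester so that C3 bonds to C4 and C2 to O1.
- Stereochemistry: the lower unit comes from the chiral pool; C2/C3 cis from the Z alkene; C4 trans from the peri 5-benzyloxy group; absolute sense from a chiral phosphoric acid; both carbinol epimers converge on one planar intermediate.

Key step: step 9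

Assumption: the carbinol carbon of 11 (both epimers) and the exocyclic C=C of 15 (not configurationally fixed) are written without descriptor. Whichever enantiomer of the phosphoric acid gives 16 is meant; which antipode screens the required face cannot be predicted with confidence for this substrate.

**Step 1**
Reactants: 1 (−)-epicatechin
Product: 2 5,7,3',4'-tetra-O-benzyl-(−)-epicatechin
Conditions: BnBr (4.4 equiv), K2CO3, DMF, 0 °C → rt
Reagents that add atoms: benzyl bromide, BrCc1ccccc1
Why: Williamson etherification in which carbonate deprotonates only the four phenols, so the secondary 3-OH stays free and no stereocentre is touched.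

**Step 2**
Reactants: 2 5,7,3',4'-tetra-O-benzyl-(−)-epicatechin
Product: 3 8-bromo-5,7,3',4'-tetra-O-benzyl-(−)-epicatechin
Conditions: NBS (1.0 equiv), CH2Cl2, −78 °C → rt
Reagents that add atoms: N-bromosuccinimide, O=C1CCC(=O)N1Br
Why: Electrophilic aromatic bromination at C8, the most nucleophilic position of a 5,7-dialkoxyflavan A ring; the bromine serves as blocking group and leaves iodine as the only fast-exchanging halogen later.

**Step 3**
Reactants: 3 8-bromo-5,7,3',4'-tetra-O-benzyl-(−)-epicatechin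
Product: 4 8-bromo-6-iodo-5,7,3',4'-tetra-O-benzyl-(−)-epicatechin
Conditions: NIS (1.1 equiv), CH2Cl2/MeCN, 0 °C → rt, dark
Reagents that add atoms: N-iodosuccinimide, O=C1CCC(=O)N1I
Why: Electrophilic aromatic iodination at C6, the only free A-ring position (two ortho oxygens, para to O1) and far more activated than the B ring.

**Step 4**
Reactants: 4 8-bromo-6-iodo-5,7,3',4'-tetra-O-benzyl-(−)-epicatechin; 5 3,4,5-tris(benzyloxy)benzoic acid
Product: 6 8-bromo-6-iodo-5,7,3',4'-tetra-O-benzyl-(−)-epicatechin 3-O-[3,4,5-tris(benzyloxy)benzoate]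
Conditions: DCC, DMAP, CH2Cl2, rt
Reagents that add atoms: none
Why: Steglich esterification acylates the 3-OH on oxygen, so C3 keeps its configuration.

**Step 5**
Reactants: 7 3,5-bis(benzyloxy)phenol
Product: 8 2,4-bis(benzyloxy)-6-hydroxybenzaldehyde
Conditions: (CH2O)n, MgCl2, Et3N, MeCN, reflux
Reagents that add atoms: paraformaldehyde (as formaldehyde), C=O
Why: Magnesium-mediated ortho-formylation (Casnati–Skattebøl), in which the magnesium phenolate delivers formaldehyde only to the ortho position, and the two ortho positions of 7 are equivalent.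

**Step 6**
Reactants: 6 8-bromo-6-iodo-5,7,3',4'-tetra-O-benzyl-(−)-epicatechin 3-O-[3,4,5-tris(benzyloxy)benzoate]; 8 2,4-bis(benzyloxy)-6-hydroxybenzaldehyde
Product: 11 8-bromo-6-{[2,4-bis(benzyloxy)-6-hydroxyphenyl](hydroxy)methyl}-5,7,3',4'-tetra-O-benzyl-(−)-epicatechin 3-O-[3,4,5-tris(benzyloxy)benzoate] (both carbinol epimers), via sodium 3,5-bis(benzyloxy)-2-formylphenolate 9 (not isolated), via the C6 arylmagnesium chloride of the lower unit 10 (not isolated)
Conditions: 8, NaH (1.0 equiv), THF, 0 °C; 6 (1.2 equiv), i-PrMgCl·LiCl (1.15 equiv), THF, −40 °C; combine, −40 °C → rt; aq NH4Cl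
Reagents that add atoms: none
Why: Iodine–magnesium exchange with the turbo-Grignard reagent is much faster at C–I than at C–Br and tolerates the ester at low temperature, and the aryl Grignard then adds 1,2 to the aldehyde of the pre-formed phenolate, the uncontrolled carbinol centre being of no consequence because step 9 destroys it.

**Step 7**
Reactants: 12 3,4-bis(benzyloxy)benzaldehyde
Product: 13 1,2-bis(benzyloxy)-4-ethynylbenzene
Conditions: dimethyl (1-diazo-2-oxopropyl)phosphonate, K2CO3, MeOH/THF, rt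
Reagents that add atoms: dimethyl (1-diazo-2-oxopropyl)phosphonate (Ohira–Bestmann reagent), CC(=O)C(=[N+]=[N-])P(=O)(OC)OC
Why: Seyferth–Gilbert homologation in its Ohira–Bestmann form converts the aromatic aldehyde into the terminal alkyne under mild base that leaves benzyl ethers untouched.

**Step 8**
Reactants: 13 1,2-bis(benzyloxy)-4-ethynylbenzene; 5 3,4,5-tris(benzyloxy)benzoic acid
Product: 14 (Z)-2-[3,4-bis(benzyloxy)phenyl]ethenyl 3,4,5-tris(benzyloxy)benzoate
Conditions: [Ru(η3-methallyl)2(dppb)] (2 mol %), toluene, 65 °C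
Reagents that add atoms: none
Why: Ruthenium-catalysed anti-Markovnikov hydro-oxycarbonylation of a terminal alkyne via a ruthenium vinylidene, which places the carboxylate on the terminal carbon and gives the Z enol ester.

**Step 9**
Reactants: 11 the o-hydroxybenzhydrol (both carbinol epimers); 14 (Z)-2-[3,4-bis(benzyloxy)phenyl]ethenyl 3,4,5-tris(benzyloxy)benzoate
Product: 16 tetradeca-O-benzyl-8-bromo-procyanidin B-5 3,3'-di-O-gallate (upper unit 2,3-cis-3,4-trans, 4β→6 linked), via the o-quinone methide 15 (not isolated)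
Conditions: TRIP (10 mol %) of the handedness required for 16, 14 (2 equiv), 5 Å MS, toluene, 0 → 40 °C
Reagents that add atoms: none
Why: Proposed new method: the acid ionises both carbinol epimers of 11 to the same o-quinone methide 15 (stereoconvergent), which as its hydrogen-bonded phosphate complex should add the Z enol ester 14 in an asynchronous inverse-electron-demand oxa-[4+2] cycloaddition, with C4–C3 bonding leading and O1–C2 following because the positive charge building at C2 is carried by the para-benzyloxy B ring far better than an acyloxy group could carry it at C3; the closest known reaction type is the chiral-phosphoric-acid-catalysed hetero-Diels–Alder reaction of o-hydroxybenzhydrol-derived o-quinone methides with donor styrenes and enamides to 2,4-diarylchromans, which has not been shown with a β-acyloxystyrene or with a flavanyl group on the methide carbon. The pyran ring is closed by the cycloaddition itself, the four atoms O=C8a–C4a=C4 of 15 joining C3=C2 of 14 (if the event is stepwise, the second bond is a 6-exo-trig capture of the benzylic cation by the phenol oxygen). C2 and C3 should come out cis because the Z double bond adds suprafacially. C4 should come out trans to the C3 oxygen because the 5-benzyloxy group, peri to C4, pushes the bulky D-ring aryl into the pseudoaxial position, and only the approach with the B ring equatorial and the gallate axial avoids a 1,3-diaxial aryl/aryl contact, which is the 2,3-cis-3,4-trans (4β) arrangement. The absolute sense must come from the catalyst, whose BINOL phosphate bound at the quinone methide oxygen screens one face, since the stereocentres of the lower unit are too far from C4 to select a face. The step also needs chemoselectivity for the dienophile, secured by the C8 bromine and the full benzylation of the lower unit (no free nucleophilic arene position or hydroxyl) and by the sieves that take up the water.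

**Step 10**
Reactants: 16 tetradeca-O-benzyl-8-bromo-procyanidin B-5 3,3'-di-O-gallate
Product: 17 procyanidin B-5 3,3'-di-O-gallate
Conditions: H2 (1 atm), Pd(OH)2/C, Et3N (1.1 equiv), THF/MeOH/H2O, rt
Reagents that add atoms: none
Why: Palladium-catalysed hydrogenolysis cleaves all fourteen benzyl ethers and reduces the aryl C–Br bond in the same operation (Et3N takes up HBr), while the gallate esters, the pyran C–O bonds and all stereocentres are left as they are.

**Compound list**
1 | (−)-epicatechin | O[C@@H]1Cc2c(O)cc(O)cc2O[C@@H]1c1ccc(O)c(O)c1 | starting material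
2 | 5,7,3',4'-tetra-O-benzyl-(−)-epicatechin, (2R,3R) | O[C@@H]1Cc2c(OCc3ccccc3)cc(OCc3ccccc3)cc2O[C@@H]1c1ccc(OCc2ccccc2)c(OCc2ccccc2)c1 | intermediate
3 | 8-bromo-5,7,3',4'-tetra-O-benzyl-(−)-epicatechin | O[C@@H]1Cc2c(OCc3ccccc3)cc(OCc3ccccc3)c(Br)c2O[C@@H]1c1ccc(OCc2ccccc2)c(OCc2ccccc2)c1 | intermediate
4 | 8-bromo-6-iodo-5,7,3',4'-tetra-O-benzyl-(−)-epicatechin | O[C@@H]1Cc2c(OCc3ccccc3)c(I)c(OCc3ccccc3)c(Br)c2O[C@@H]1c1ccc(OCc2ccccc2)c(OCc2ccccc2)c1 | intermediate
5 | 3,4,5-tris(benzyloxy)benzoic acid | OC(=O)c1cc(OCc2ccccc2)c(OCc2ccccc2)c(OCc2ccccc2)c1 | starting material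
6 | 8-bromo-6-iodo-5,7,3',4'-tetra-O-benzyl-(−)-epicatechin 3-O-[3,4,5-tris(benzyloxy)benzoate] | O=C(O[C@@H]1Cc2c(OCc3ccccc3)c(I)c(OCc3ccccc3)c(Br)c2O[C@@H]1c1ccc(OCc2ccccc2)c(OCc2ccccc2)c1)c1cc(OCc2ccccc2)c(OCc2ccccc2)c(OCc2ccccc2)c1 | intermediate
7 | 3,5-bis(benzyloxy)phenol | Oc1cc(OCc2ccccc2)cc(OCc2ccccc2)c1 | starting material
8 | 2,4-bis(benzyloxy)-6-hydroxybenzaldehyde | O=Cc1c(O)cc(OCc2ccccc2)cc1OCc1ccccc1 | intermediate
9 | sodium 3,5-bis(benzyloxy)-2-formylphenolate | [Na+].[O-]c1cc(OCc2ccccc2)cc(OCc2ccccc2)c1C=O | intermediate (not isolated)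
10 | C6 arylmagnesium chloride of the lower unit (8-bromo-tetra-O-benzyl-epicatechin 3-O-tribenzylgallate, MgCl at C6; LiCl complex) | O=C(O[C@@H]1Cc2c(OCc3ccccc3)c([Mg]Cl)c(OCc3ccccc3)c(Br)c2O[C@@H]1c1ccc(OCc2ccccc2)c(OCc2ccccc2)c1)c1cc(OCc2ccccc2)c(OCc2ccccc2)c(OCc2ccccc2)c1 | intermediate (not isolated)
11 | 8-bromo-6-{[2,4-bis(benzyloxy)-6-hydroxyphenyl](hydroxy)methyl}-5,7,3',4'-tetra-O-benzyl-(−)-epicatechin 3-O-[3,4,5-tris(benzyloxy)benzoate], both carbinol epimers | O=C(O[C@@H]1Cc2c(OCc3ccccc3)c(C(O)c3c(O)cc(OCc4ccccc4)cc3OCc3ccccc3)c(OCc3ccccc3)c(Br)c2O[C@@H]1c1ccc(OCc2ccccc2)c(OCc2ccccc2)c1)c1cc(OCc2ccccc2)c(OCc2ccccc2)c(OCc2ccccc2)c1 | intermediate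
12 | 3,4-bis(benzyloxy)benzaldehyde | O=Cc1ccc(OCc2ccccc2)c(OCc2ccccc2)c1 | starting material
13 | 1,2-bis(benzyloxy)-4-ethynylbenzene | C#Cc1ccc(OCc2ccccc2)c(OCc2ccccc2)c1 | intermediate
14 | (Z)-2-[3,4-bis(benzyloxy)phenyl]ethenyl 3,4,5-tris(benzyloxy)benzoate | O=C(O/C=C\c1ccc(OCc2ccccc2)c(OCc2ccccc2)c1)c1cc(OCc2ccccc2)c(OCc2ccccc2)c(OCc2ccccc2)c1 | intermediate
15 | o-quinone methide: lower unit of 11 carrying at C6 a [2,4-bis(benzyloxy)-6-oxocyclohexa-2,4-dien-1-ylidene]methyl group (C=C geometry not fixed) | O=C(O[C@@H]1Cc2c(OCc3ccccc3)c(C=C3C(=O)C=C(OCc4ccccc4)C=C3OCc3ccccc3)c(OCc3ccccc3)c(Br)c2O[C@@H]1c1ccc(OCc2ccccc2)c(OCc2ccccc2)c1)c1cc(OCc2ccccc2)c(OCc2ccccc2)c(OCc2ccccc2)c1 | intermediate (not isolated)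
16 | tetradeca-O-benzyl-8-bromo-procyanidin B-5 3,3'-di-O-gallate: 5,7,3',4'-tetra-O-benzyl-3-O-(tri-O-benzylgalloyl)epicatechin-(4β→6)-8-bromo-5,7,3',4'-tetra-O-benzyl-3-O-(tri-O-benzylgalloyl)epicatechin; upper unit 2,3-cis-3,4-trans, same spatial arrangement as in 17 | O=C(O[C@@H]1[C@@H](c2c(OCc4ccccc4)c(Br)c3c(c2OCc2ccccc2)C[C@@H](OC(=O)c2cc(OCc4ccccc4)c(OCc4ccccc4)c(OCc4ccccc4)c2)[C@@H](c2ccc(OCc4ccccc4)c(OCc4ccccc4)c2)O3)c2c(OCc3ccccc3)cc(OCc3ccccc3)cc2O[C@@H]1c1ccc(OCc2ccccc2)c(OCc2ccccc2)c1)c1cc(OCc2ccccc2)c(OCc2ccccc2)c(OCc2ccccc2)c1 | intermediate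
17 | procyanidin B-5 3,3'-di-O-gallate (upper unit 2R,3R,4S; lower unit 2R,3R) | O=C(O[C@@H]1[C@@H](c2c(O)cc3c(c2O)C[C@@H](OC(=O)c2cc(O)c(O)c(O)c2)[C@@H](c2ccc(O)c(O)c2)O3)c2c(O)cc(O)cc2O[C@@H]1c1ccc(O)c(O)c1)c1cc(O)c(O)c(O)c1 | target

**Count**
Total steps: 10. Longest linear sequence: 7 (steps 1, 2, 3, 4, 6, 9, 10).

**Steps most likely to fail**

Step 9 (proposed new method). Three processes may defeat it:
- the cycloaddition may be too slow, because the heterodiene is heavily stabilised by five alkoxy donors and the enol ester is only a moderate nucleophile;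
- a stepwise ionic course, with participation of the ester carbonyl at the C2 cation, may erode the 2,3-cis relationship;
- facial selection by the catalyst may be poor.

The fallback is the known flavan-4-yl cation coupling. It sets out from 2 and 3 and comes back at 16. Compound 2 is oxidised at C4 with DDQ in the presence of 2-ethoxyethanol (CH2Cl2, rt) to 4β-(2-ethoxyethoxy)-5,7,3',4'-tetra-O-benzylepicatechin F1. TMSOTf-promoted condensation of F1 with an excess of 3 (CH2Cl2, −78 °C) should attack C6 of 3, since C8 is blocked, from the face anti to the 3-OH, to give the 4β→6 linked 8-bromo-octa-O-benzyl dimer diol F2. Double Steglich galloylation of F2 with 5 (DCC, DMAP) gives 16.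

Step 6. Three processes may defeat it:
- iodine–magnesium exchange at the doubly ortho-alkoxylated, electron-rich carbon may be slow;
- the aryl Grignard may attack the gallate ester;
- addition to the phenolate-deactivated, di-ortho-substituted aldehyde may be sluggish.

The fallback reverses the polarity. It sets out from 3 (with 5 and 7) and comes back at 11. Compound 3 is esterified with 5 (DCC, DMAP) to 8-bromo-5,7,3',4'-tetra-O-benzylepicatechin 3-O-[3,4,5-tris(benzyloxy)benzoate] F3. Vilsmeier–Haack formylation (POCl3, DMF) at the only free A-ring position gives the 6-carbaldehyde F4. The bromomagnesium phenolate of 7 (EtMgBr, then toluene/CH2Cl2, rt) is then added to F4 in an ortho-specific, chelate-controlled hydroxyalkylation that gives 11.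

Step 8. Incomplete Z selectivity or partial Markovnikov addition would pass geometric impurity on as 2,3-trans material in step 9. The fallback builds the Z geometry at boron first. It sets out from 13 and comes back at 14. Rhodium-catalysed trans-hydroboration of 13 with pinacolborane ([Rh(cod)Cl]2, P(i-Pr)3, Et3N) gives the (Z)-alkenyl pinacolboronate F5. KHF2 converts F5 into the potassium (Z)-alkenyltrifluoroborate F6. Copper-catalysed oxidative C–O coupling of the Chan–Lam type between F6 and acid 5 (Cu(I) salt, DMAP, O2, 4 Å MS) should proceed with retention of the double-bond geometry to give 14.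

**Further compounds**
F1 | step 9 | 4β-(2-ethoxyethoxy)-5,7,3',4'-tetra-O-benzylepicatechin | O[C@@H]1[C@@H](OCCOCC)c2c(OCc3ccccc3)cc(OCc3ccccc3)cc2O[C@@H]1c1ccc(OCc2ccccc2)c(OCc2ccccc2)c1
F2 | step 9 | 5,7,3',4'-tetra-O-benzylepicatechin-(4β→6)-8-bromo-5,7,3',4'-tetra-O-benzylepicatechin (dimer diol) | O[C@@H]1[C@@H](c2c(OCc4ccccc4)c(Br)c3c(c2OCc2ccccc2)C[C@@H](O)[C@@H](c2ccc(OCc4ccccc4)c(OCc4ccccc4)c2)O3)c2c(OCc3ccccc3)cc(OCc3ccccc3)cc2O[C@@H]1c1ccc(OCc2ccccc2)c(OCc2ccccc2)c1
F3 | step 6 | 8-bromo-5,7,3',4'-tetra-O-benzylepicatechin 3-O-[3,4,5-tris(benzyloxy)benzoate] | O=C(O[C@@H]1Cc2c(OCc3ccccc3)cc(OCc3ccccc3)c(Br)c2O[C@@H]1c1ccc(OCc2ccccc2)c(OCc2ccccc2)c1)c1cc(OCc2ccccc2)c(OCc2ccccc2)c(OCc2ccccc2)c1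
F4 | step 6 | 8-bromo-6-formyl-5,7,3',4'-tetra-O-benzylepicatechin 3-O-[3,4,5-tris(benzyloxy)benzoate] | O=C(O[C@@H]1Cc2c(OCc3ccccc3)c(C=O)c(OCc3ccccc3)c(Br)c2O[C@@H]1c1ccc(OCc2ccccc2)c(OCc2ccccc2)c1)c1cc(OCc2ccccc2)c(OCc2ccccc2)c(OCc2ccccc2)c1
F5 | step 8 | (Z)-2-{2-[3,4-bis(benzyloxy)phenyl]ethenyl}-4,4,5,5-tetramethyl-1,3,2-dioxaborolane | CC1(C)OB(/C=C\c2ccc(OCc3ccccc3)c(OCc3ccccc3)c2)OC1(C)C
F6 | step 8 | potassium (Z)-{2-[3,4-bis(benzyloxy)phenyl]ethenyl}trifluoroborate | [K+].F[B-](F)(F)/C=C\c1ccc(OCc2ccccc2)c(OCc2ccccc2)c1
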